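## Retrosynthetic overview

1. Last disconnection: the stilbene aryl–vinyl bond, made by a Mizoroki–Heck coupling of a vinyl-benzodioxane with an iodoresorcinol; the vinyl group comes from an aldehyde.
2. Key disconnection: both alkyl C–O bonds of the dioxane ring, leading back to a pyrogallol aldehyde and an (E)-cinnamyl alcohol of the sinapyl type. One enantioselective oxidative annulation forms the two C–O bonds and both stereocentres.
3. The sinapyl-type alcohol goes back to a 4-hydroxy-3,5-dimethoxybenzaldehyde by ester reduction and Wittig olefination.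
4. Ring order: the three benzene rings (ring A syringyl, ring C from the pyrogallol aldehyde, ring D resorcinol) are bought. The only ring made is the 1,4-dioxane ring B, in step 3.

Assumption: the sense of induction of step 3 cannot be predicted with certainty; the ligand is used as the enantiomer giving the (2S,3S) product, and the first run shows which one that is.

Benzodioxane numbering used throughout (that of aldehyde 6): O-1 is the oxygen flanked by the free ring hydroxyl, C-2 carries CH2OH, C-3 carries the syringyl group.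

## Route

Step 1
Reactants: 1 syringaldehyde (4-hydroxy-3,5-dimethoxybenzaldehyde)
Product: 2 ethyl (E)-sinapate, ethyl (2E)-3-(4-hydroxy-3,5-dimethoxyphenyl)prop-2-enoate
Conditions: Ph3P=CHCO2Et (1.3 equiv), toluene, 100 °C, 6 h
Reagents that add atoms: ethyl (triphenylphosphoranylidene)acetate, CCOC(=O)C=P(c1ccccc1)(c1ccccc1)c1ccccc1
Why: Wittig olefination with a stabilised ylide is E-selective and runs on the unprotected hydroxybenzaldehyde.

Step 2
Reactants: 2 ethyl (E)-sinapate
Product: 3 (E)-sinapyl alcohol, 4-[(1E)-3-hydroxyprop-1-en-1-yl]-2,6-dimethoxyphenol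
Conditions: i-Bu2AlH (4 equiv), toluene/THF, −78 → 0 °C; EtOH, then aq. potassium sodium tartrate
Reagents that add atoms: none
Why: 1,2-reduction of the unsaturated ester by a dialkylaluminium hydride (one equivalent is spent on the phenol) gives the allylic alcohol with the E-alkene untouched, and the neutral tartrate work-up spares the acid-sensitive product.

Step 3
Reactants: 3 (E)-sinapyl alcohol; 4 3,4,5-trihydroxybenzaldehyde
Product: 6 (2S,3S)-8-hydroxy-3-(4-hydroxy-3,5-dimethoxyphenyl)-2-(hydroxymethyl)-2,3-dihydro-1,4-benzodioxine-6-carbaldehyde (trans), via quinone methide 5 (not isolated)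
Conditions: PdCl2(MeCN)2 (5 mol %), t-Bu-Quinox [2-(4-tert-butyl-4,5-dihydro-1,3-oxazol-2-yl)quinoline] (7.5 mol %, the enantiomer matched to the (2S,3S) product), KHCO3 (30 mol %), 2,6-dimethyl-1,4-benzoquinone (1.2 equiv), dry THF/toluene 1:1, 0 °C → rt, N2; 3 added over 6 h to 4 (1.5 equiv)
Reagents that add atoms: none
Why: Proposed new method: the most acidic phenol of 4 (the 4-OH, para to CHO; the syringyl OH of 3 is less acidic and hindered) is delivered by the chiral divalent-palladium/quinoline–oxazoline complex across the alkene of 3 with O at the carbon next to CH2OH and Pd at the benzylic carbon, the ligand choosing the alkene face and so setting C-2; the para-hydroxyl then expels zerovalent palladium to give quinone methide 5, either of the two equivalent flanking phenols closes ring B by intramolecular 1,6-oxa-addition to give the trans ring with both substituents equatorial (C-3), and the benzoquinone returns palladium to the divalent state; the closest known reaction types are the palladium-catalysed enantioselective dioxygenation of vinylphenols through quinone methides and the palladium-catalysed oxidative 1,2-dioxygenation of 1,3-dienes with catechols.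

Step 4
Reactants: 6 (2S,3S)-8-hydroxy-3-(4-hydroxy-3,5-dimethoxyphenyl)-2-(hydroxymethyl)-2,3-dihydro-1,4-benzodioxine-6-carbaldehyde
Product: 7 (2S,3S)-6-ethenyl-3-(4-hydroxy-3,5-dimethoxyphenyl)-2-(hydroxymethyl)-2,3-dihydro-1,4-benzodioxin-8-ol (numbered as in 6)
Conditions: Ph3PCH3Br (4.5 equiv), KOt-Bu (4.4 equiv), THF, 0 °C → rt; aq. NH4Cl
Reagents that add atoms: methyltriphenylphosphonium bromide, C[P+](c1ccccc1)(c1ccccc1)c1ccccc1.[Br-]
Why: Wittig methylenation with excess ylide (two equivalents are held by the phenols) works because the aldehyde is meta to the ring phenoxide and stays electrophilic, and neither stereocentre is acidic.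

Step 5
Reactants: 7 (2S,3S)-6-ethenyl-3-(4-hydroxy-3,5-dimethoxyphenyl)-2-(hydroxymethyl)-2,3-dihydro-1,4-benzodioxin-8-ol; 8 5-iodoresorcinol (5-iodobenzene-1,3-diol)
Product: 9 5-[(E)-2-[(2S,3S)-8-hydroxy-3-(4-hydroxy-3,5-dimethoxyphenyl)-2-(hydroxymethyl)-2,3-dihydro-1,4-benzodioxin-6-yl]ethenyl]benzene-1,3-diol (CNP0319597.1)
Conditions: Pd(OAc)2 (5 mol %), n-Bu4NCl (1 equiv), NaHCO3 (3 equiv), DMF, 80 °C, Ar
Reagents that add atoms: none
Why: Mizoroki–Heck coupling of the aryl iodide at the terminal alkene carbon, followed by syn β-hydride elimination, gives the E-stilbene directly, tolerates free phenols and alcohols, and the mild bicarbonate base leaves the two ring stereocentres alone.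

## Compound list

1 | syringaldehyde (4-hydroxy-3,5-dimethoxybenzaldehyde) | COc1cc(C=O)cc(OC)c1O | starting material
2 | ethyl (E)-sinapate | CCOC(=O)/C=C/c1cc(OC)c(O)c(OC)c1 | intermediate
3 | (E)-sinapyl alcohol | OC/C=C/c1cc(OC)c(O)c(OC)c1 | intermediate
4 | 3,4,5-trihydroxybenzaldehyde | O=Cc1cc(O)c(O)c(O)c1 | starting material
5 | quinone methide, 4-[(2R)-2-(4-formyl-2,6-dihydroxyphenoxy)-3-hydroxypropylidene]-2,6-dimethoxycyclohexa-2,5-dien-1-one (R by CIP; same spatial arrangement as C-2 of 6), not isolated | COC1=CC(=C[C@H](CO)Oc2c(O)cc(C=O)cc2O)C=C(OC)C1=O | intermediate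
6 | (2S,3S)-8-hydroxy-3-(4-hydroxy-3,5-dimethoxyphenyl)-2-(hydroxymethyl)-2,3-dihydro-1,4-benzodioxine-6-carbaldehyde | COc1cc([C@@H]2Oc3cc(C=O)cc(O)c3O[C@H]2CO)cc(OC)c1O | intermediate
7 | (2S,3S)-6-ethenyl-3-(4-hydroxy-3,5-dimethoxyphenyl)-2-(hydroxymethyl)-2,3-dihydro-1,4-benzodioxin-8-ol | COc1cc([C@@H]2Oc3cc(C=C)cc(O)c3O[C@H]2CO)cc(OC)c1O | intermediate
8 | 5-iodoresorcinol (5-iodobenzene-1,3-diol) | Oc1cc(O)cc(I)c1 | starting material
9 | 5-[(E)-2-[(2S,3S)-8-hydroxy-3-(4-hydroxy-3,5-dimethoxyphenyl)-2-(hydroxymethyl)-2,3-dihydro-1,4-benzodioxin-6-yl]ethenyl]benzene-1,3-diol | COc1cc([C@@H]2Oc3cc(/C=C/c4cc(O)cc(O)c4)cc(O)c3O[C@H]2CO)cc(OC)c1O | target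

## Step count and risks

Total step count: 5. Longest linear sequence: 5 (1 → 2 → 3 → 6 → 7 → 9); compounds 4 and 8 are bought.

The three steps most likely to fail:

**Step 3 (the proposed new annulation).** The risks are oxidation of the pyrogallol unit of 4 by the quinone, chelation of palladium by the catechol, and low enantioselectivity. The fallback uses known chemistry, sets out from 3 and 4 and comes back at 6. The two are joined by the biomimetic oxidative coupling with Ag2CO3 (2.2 equiv, acetone/toluene, rt, dark). The sinapyl phenoxyl radical couples through its β-carbon with the semiquinone oxygen para to CHO, giving the quinone methide as a racemate, that is 5 together with the mirror-image quinone methide F1 (not isolated). This closes to the racemic trans aldehyde, that is 6 together with the mirror-image aldehyde F2. After silica chromatography the enantiomers are separated by preparative HPLC on a cellulose tris(3,5-dimethylphenylcarbamate) phase, and 6 is carried into step 4.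

**Step 5 (Heck coupling on an electron-rich, unprotected vinylphenol).** The risks are 1,1-diaryl regioisomer and oligomerisation of 7. The fallback sets out from 7 and comes back at 9. Commercial 3,5-dihydroxybenzaldehyde is methylenated (Ph3PCH3Br, KOt-Bu, THF) to 3,5-dihydroxystyrene F3. Olefin cross-metathesis of 7 with F3 (3 equiv) and the second-generation Hoveyda–Grubbs catalyst (5 mol %, CH2Cl2/THF, 40 °C, ethene swept out with Ar) gives the E-stilbene 9. The homodimer of F3 is removed by chromatography.

**Step 4 (methylenation in the presence of three acidic OH groups).** The risks are poor solubility of the polyanion and attack of the ylide on a ring-opened quinone methide. The fallback sets out from 6 and comes back at 7, changing to a protect–olefinate–deprotect sequence. TBSCl (4 equiv) and imidazole in DMF give the tris-TBS aldehyde F4. Ph3P=CH2 (1.3 equiv, THF, 0 °C) gives the tris-TBS styrene F5. Bu4NF buffered with AcOH (THF, 0 °C) returns 7.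

## Further compounds

F1 | step 3 | mirror-image quinone methide, 4-[(2S)-2-(4-formyl-2,6-dihydroxyphenoxy)-3-hydroxypropylidene]-2,6-dimethoxycyclohexa-2,5-dien-1-one (not isolated) | COC1=CC(=C[C@@H](CO)Oc2c(O)cc(C=O)cc2O)C=C(OC)C1=O
F2 | step 3 | mirror-image aldehyde, (2R,3R)-8-hydroxy-3-(4-hydroxy-3,5-dimethoxyphenyl)-2-(hydroxymethyl)-2,3-dihydro-1,4-benzodioxine-6-carbaldehyde | COc1cc([C@H]2Oc3cc(C=O)cc(O)c3O[C@@H]2CO)cc(OC)c1O
F3 | step 5 | 3,5-dihydroxystyrene (5-ethenylbenzene-1,3-diol) | C=Cc1cc(O)cc(O)c1
F4 | step 4 | tris-TBS aldehyde, (2S,3S)-8-(tert-butyldimethylsilyloxy)-2-[(tert-butyldimethylsilyloxy)methyl]-3-[4-(tert-butyldimethylsilyloxy)-3,5-dimethoxyphenyl]-2,3-dihydro-1,4-benzodioxine-6-carbaldehyde | COc1cc([C@@H]2Oc3cc(C=O)cc(O[Si](C)(C)C(C)(C)C)c3O[C@H]2CO[Si](C)(C)C(C)(C)C)cc(OC)c1O[Si](C)(C)C(C)(C)C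
F5 | step 4 | tris-TBS styrene, the 6-ethenyl analogue of F4 | COc1cc([C@@H]2Oc3cc(C=C)cc(O[Si](C)(C)C(C)(C)C)c3O[C@H]2CO[Si](C)(C)C(C)(C)C)cc(OC)c1O[Si](C)(C)C(C)(C)C
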